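Atom numbers follow the daucane skeleton and are kept for every intermediate: ring B (five-membered) is C1–C2–C3–C4–C5, ring A (seven-membered) is C1–C5–C6–C7–C8–C9–C10, and β is the face of the C1 methyl group. TBS = tert-butyldimethylsilyl.

Compound numbers used throughout: **1** 2-methylcyclopentane-1,3-dione; **2** its isobutyl vinylogous ester; **4** the C4-isopropyl derivative; **6** the C4 ketol; **7** its TBS ether; **9** the alkynyl enone; **10** the C2 allylic alcohol; **11** the cyclopropane; **12** the terminal alkyne; **13** the methyl ketone; **14** the siloxyvinylcyclopropane; **15** 1-(trimethylsilyl)propyne; **16** the cycloadduct; **18** the C6 ketone; **19** the dihydroxy ketone; **20** the triol; **21** angelic acid; **23** the target. Compounds **3**, **5**, **8**, **17** and **22** are formed and consumed in the flask.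

## Analysis of the target

Compound 23 is a daucane diester: a trans-fused bicyclo[5.3.0]decane in which cyclopentane ring B (C1–C5) shares the C1–C5 bond with cycloheptene ring A (C1, C5–C10; olefin C8=C9, methyl on C8). It has five stereocentres, all on or next to the ring fusion: quaternary C1 (β-methyl), C2 (α-angeloyloxy), the tertiary carbinol C4 (β-OH, α-isopropyl), C5 (α-H) and C6 (α-angeloyloxy), that is 1R,2S,4R,5S,6S. C5 lies between two fully substituted carbons. The C2 and C4 oxygens are trans across ring B, and the C4 hydroxyl and C6 stand on the same (β) side of ring B, so the C4 hydroxyl can reach C6. The sensitive groups are: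

- the two angelates, which isomerise to tiglates under nucleophilic catalysis;
- the tertiary C4 hydroxyl, which is β to C6 and so invites elimination or retro-aldol cleavage whenever C6 is a ketone, and ether formation with a C8 cation in acid;
- the C8=C9 olefin, which is β,γ to C6 and drifts into conjugation under enolising conditions.

The difficulty is a seven-membered ring with an exactly placed trisubstituted olefin next to quaternary C1 and crowded C5, combined with three oxygenated carbons of fixed relative configuration. The strategy rests on the fact that ring A divides into a two-carbon unit C8–C9 that is a propyne (methyl on C8) and a five-carbon unit C7–C6–C5–C1–C10. The latter is present in a cyclopropane C1–C5–C10 fused to the α face of ring B that carries on C5 a vinyl group C6=C7 oxygenated at C6.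

## Retrosynthetic reasoning

**Ester C–O bonds (23 ⇒ 20 + 21).** The angelates are cut first because they are the most fragile groups; attached last, no later step can isomerise them. The tertiary C4 hydroxyl needs no protection, since it is not acylated under conditions that esterify the secondary C2 and C6 hydroxyls. The forward step must acylate two hindered secondary alcohols of 20 with 21 without Z-to-E isomerisation.

**C6–H bond (20 ⇒ 19 ⇒ 18).** C6 is taken back to the ketone of 19 because the free C4 hydroxyl sits on the β face beside C6 and can deliver hydride to that face, which gives the α-carbinol. An undirected hydride would be expected from the α face, away from the angular methyl. Compound 19 is the desilylated form of 18, whose silyl ethers serve only the earlier steps.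

**C5–H and C9–H bonds (18 ⇒ 16, through 17).** The C6 ketone with its C5 hydrogen is the hydrolysis product of a C5=C6 silyl enol ether, and the C9 hydrogen replaces a silyl group; one acid treatment removes both. The gain is diene 16, in which C5 is sp2 and the C8=C9 bond already exists. The forward step must protonate C5 on the α face under kinetic control and replace silicon at C9 without moving the olefin.

**C7–C8 and C9–C10 bonds (16 ⇒ 14 + 15).** This is the only disconnection that opens ring A. It is made here because 16 is a 1,4-cycloheptadiene whose two double bonds are exactly those left by the union of a vinylcyclopropane with an alkyne. Cuts elsewhere in ring A (C5–C6 or C1–C10) would require the ring-forming step to create a stereocentre or the quaternary carbon. Here C1 is quaternary beforehand and the ring closure creates no stereocentre. The forward reaction must open the C5–C10 bond of the cyclopropane and orient alkyne 15 with silicon on C9.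

**Enol ether and masked acetyl group (14 ⇒ 13 ⇒ 12 ⇒ 11).** The silyl enol ether derives from methyl ketone 13, which can enolise only toward C7; the same silylating agent covers the C2 hydroxyl. The acetyl group is carried as an alkyne (12, 11). A ketone or enol ether on C5 would not survive, or would disturb, the hydride reduction at C2 and the zinc carbenoid addition, whereas an alkyne is inert to both and is hydrated afterwards.

**C1–C10 and C5–C10 bonds (11 ⇒ 10).** Removing the cyclopropane methylene leaves the tetrasubstituted C1=C5 olefin of allylic alcohol 10. C1 and C5 are set here, by a zinc carbenoid bound to the C2 oxygen that adds on the α face. The C4 oxygen is allylic to the same olefin on the opposite face, so it must be silylated first or it would direct to the β face.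

**C2–H bond (10 ⇒ 9).** The C2 carbinol comes from enone 9 by catalyst-controlled reduction. Because C4 is already in place, any residual wrong C4 enantiomer becomes a separable diastereomer or stays behind as ketone.

**C5–C6 bond (9 ⇒ 7, via 8).** The alkynyl group on C5 and the C2 carbonyl of 9 result from 1,2-addition and transposition on vinylogous ester 7. The C6–C7 unit adds as an acetylide to the C5 carbonyl, and the enol ether carbon becomes the C2 ketone.

**C4–O and C4–isopropyl bonds (7 ⇒ 6 ⇒ 4 ⇒ 2 ⇒ 1).** C4 is the α′-carbon of vinylogous ester 2 and can be substituted twice through its enolates, first with carbon, then with oxygen. With oxidation second, the stereocentre is created from a planar enolate by a chiral oxygen-transfer reagent. All ring B carbons and the C1 methyl come from 1. Addition of an isopropyl nucleophile to a C4 ketone was rejected: on an achiral ring it gives racemic carbinol, and once C2 is set it would enter trans to the C2 oxygen, which is the wrong diastereomer.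

## Alternatives that were turned down

**Alternative 1:** transannular closure of a ten-membered ring.
- Disconnection: the C1–C5 bond and the C4–O bond, leading to the ten-membered epoxy diene A2 (cis C1–C2 epoxide, E olefin C4=C5 and Z olefin C8=C9, C6 silyl ether).
- Key step: a Lewis acid opens the epoxide at tertiary C1, C5 of the C4=C5 olefin attacks C1 across the ring, and the C4 cation is hydrated, giving the bicyclic 2α,4β-diol A1.
- For: one step forms both rings, the C1–C5 bond and three stereocentres (C1, C5, C4), and A1 is only an acylation, a desilylation and a second acylation away from 23. On bonds and stereocentres made in the key step it is clearly stronger than the [5+2], which makes no stereocentre.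
- Against: the outcome depends on one reactive conformer of a flexible ten-membered ring. Capture of the C4 cation on the β face is not enforced by any concerted element and competes with proton loss and hydride shifts. The allylic C6 silyloxy group deactivates the attacking olefin and may itself ionise. A2, with one E and one Z trisubstituted olefin, a defined epoxide and a C6 carbinol in a medium ring, needs a long synthesis with a macrocyclisation.
- Comparison: the chosen route places each stereocentre in a separate, well-understood step on a five-membered ring whose faces are clearly differentiated, asks only regiocontrol of the ring-forming step, and reaches 14 from 1 by ordinary reactions.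

**Alternative 2:** oxygen-tethered crossed photocycloaddition with de Mayo ring expansion.
- Disconnection: C5–C6 and C1–C10 through a cyclobutane, then cleavage of C6–C10. The precursor is A4, a ring B cyclopentene (C1=C5) whose C2 oxygen carries a cyclic vinylogous ester (C6=C10–C9=O with C7 and C8).
- Key step: irradiation adds C6=C10 across C1=C5 in the crossed sense favoured by a two-atom tether, and aqueous acid then cleaves the β-alkoxy ketone by retro-aldol fragmentation to the 6,9-diketone A3.
- For: the tether through the C2 oxygen fixes the configuration of C1 as securely as the directed cyclopropanation. The C8 methyl is in place from the start, so there is no question of which alkyne carbon carries it; on that point it is stronger than the [5+2]. C5 in A3 can be equilibrated by base, because no β,γ-olefin is present; that is also stronger.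
- Against: A3 has a ketone at C9 and a saturated C8. Turning the C9 ketone into the C8=C9 olefin, and not C9=C10, while distinguishing it from the C6 ketone, costs several steps with no evident control. C5 arises cis-fused and must be inverted next to a β-hydroxy ketone. The crossed-to-straight ratio for a trisubstituted ring olefin is not assured.
- Comparison: the [5+2] delivers ring A with the C8=C9 olefin and C6 at the ketone level already correct, and four steps remain after it.

**Alternative 3:** lactone-enolate Claisen rearrangement.
- Disconnection: the C1–C10 bond, leading to the seven-membered lactone A6 (C2 carbonyl, ring oxygen on C8, vinyl group C9=C10 on C8, C4 as a ketal, C6 silyl ether).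
- Key step: an amide base and a chlorosilane give the silyl ketene acetal, which rearranges on warming to the cycloheptene acid A5 with quaternary C1.
- For: chirality transfer from C8 to C1 is intrinsic to the sigmatropic shift, and the C8=C9 olefin is formed exactly in place with no regiochemical ambiguity. On reliability of the ring-A-forming step and on olefin position it is stronger than the [5+2].
- Against: ring B is not yet formed. C3 must still be inserted between the C2 carboxyl and the C4 ketone, closing ring B at the most hindered site, and C2 and C4 (a tertiary carbinol formed by closure onto an isopropyl ketone) would be set late without obvious control. A6 needs three stereocentres in a seven-membered lactone, and its tetrasubstituted ketene acetal should form slowly.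
- Comparison: the chosen route builds ring B first, where stereocontrol is easiest, and uses one catalytic step for ring A.

Key step: step 11

Assumption: the route is written for the (10-camphorsulfonyl)oxaziridine enantiomer that hydroxylates enolate 5 on the face leading to (R)-6.

## Route

Step 1
Reactants: 1 2-methylcyclopentane-1,3-dione
Product: 2 3-isobutoxy-2-methylcyclopent-2-en-1-one
Conditions: i-BuOH, p-TsOH·H2O (cat.), toluene, reflux, Dean–Stark
Reagents that add atoms: 2-methylpropan-1-ol, CC(C)CO
Why: Acid-catalysed enol etherification of the symmetric 1,3-dione with azeotropic removal of water gives a single vinylogous ester; this frees one carbonyl (future C5) for addition and activates one CH2 (future C4).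

Step 2
Reactants: 2 3-isobutoxy-2-methylcyclopent-2-en-1-one
Product: 4 rac-3-isobutoxy-2-methyl-5-(propan-2-yl)cyclopent-2-en-1-one, via lithium enolate 3 (not isolated)
Conditions: LiN(i-Pr)2, THF, −78 °C; then i-PrI, DMPU, −78 → 0 °C
Reagents that add atoms: 2-iodopropane, CC(C)I
Why: Kinetic deprotonation of a vinylogous ester occurs at the α′-CH2 (C4), and the lithium enolate is C-alkylated by the secondary iodide in the presence of DMPU (enolate alkylation); the new C4 centre is racemic and is erased in step 3.

Step 3
Reactants: 4 rac-3-isobutoxy-2-methyl-5-(propan-2-yl)cyclopent-2-en-1-one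
Product: 6 (5R)-5-hydroxy-3-isobutoxy-2-methyl-5-(propan-2-yl)cyclopent-2-en-1-one, via lithium enolate 5 (not isolated)
Conditions: LiN(i-Pr)2, THF, −78 °C; then (10-camphorsulfonyl)oxaziridine of the enantiomeric series that gives (R)-6, −78 → −40 °C; aq NH4Cl
Reagents that add atoms: (10-camphorsulfonyl)oxaziridine (stereocentres left unspecified in the SMILES), CC1(C)C2CCC13CS(=O)(=O)N4OC34C2
Why: A second α′-deprotonation gives the planar tetrasubstituted enolate 5, which attacks the electrophilic oxygen of the enantiopure N-sulfonyloxaziridine (asymmetric enolate hydroxylation); reagent control sets C4 as R, and a moderate enantiomeric excess suffices because the minor enantiomer is removed at step 6.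

Step 4
Reactants: 6 (5R)-5-hydroxy-3-isobutoxy-2-methyl-5-(propan-2-yl)cyclopent-2-en-1-one
Product: 7 (5R)-5-(TBSO)-3-isobutoxy-2-methyl-5-(propan-2-yl)cyclopent-2-en-1-one
Conditions: TBSOTf, 2,6-lutidine, CH2Cl2, 0 °C → rt
Reagents that add atoms: tert-butyldimethylsilyl trifluoromethanesulfonate, CC(C)(C)[Si](C)(C)OS(=O)(=O)C(F)(F)F
Why: A silyl triflate with a hindered pyridine base silylates tertiary alcohols; the TBS ether blocks the C4 hydroxyl, which would otherwise direct the cyclopropanation of step 7 to the wrong face, and it is robust enough for steps 5–12.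

Step 5
Reactants: 7 (5R)-5-(TBSO)-3-isobutoxy-2-methyl-5-(propan-2-yl)cyclopent-2-en-1-one
Product: 9 (4R)-4-(TBSO)-2-methyl-4-(propan-2-yl)-3-[(trimethylsilyl)ethynyl]cyclopent-2-en-1-one, via lithium propargylic alkoxide 8 (not isolated)
Conditions: Me3SiC≡CH, n-BuLi, THF, −78 °C; then 7, −78 → 0 °C; then 1 M HCl, 0 °C
Reagents that add atoms: ethynyltrimethylsilane, C#C[Si](C)(C)C; water, O
Why: Stork–Danheiser transposition: the slim acetylide adds 1,2 to the hindered vinylogous ester carbonyl (C5), and dilute acid ionises the tertiary carbinol and hydrolyses the enol ether, so that C2 becomes the ketone and the masked acetyl group (C6–C7) sits on C5; an alkyne is used because it survives acid, hydride and zinc carbenoid.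

Step 6
Reactants: 9 (4R)-4-(TBSO)-2-methyl-4-(propan-2-yl)-3-[(trimethylsilyl)ethynyl]cyclopent-2-en-1-one
Product: 10 (1S,4R)-4-(TBSO)-2-methyl-4-(propan-2-yl)-3-[(trimethylsilyl)ethynyl]cyclopent-2-en-1-ol
Conditions: (R)-Me-CBS oxazaborolidine [(R)-1-methyl-3,3-diphenyltetrahydro-1H,3H-pyrrolo[1,2-c][1,3,2]oxazaborole] (0.2 equiv), catecholborane (1.1 equiv), toluene, −78 °C; then MeOH, aq NaOH
Reagents that add atoms: none
Why: Corey–Bakshi–Shibata reduction: with the C1=C5 side as the large group, the (R)-catalyst delivers hydride to the β face of C2 and sets C2 as S (α-OH); this sense should be matched with the bias of (4R)-9 (attack anti to isopropyl), so residual (4S)-9 reacts more slowly and ends as unreacted ketone or as the separable cis diastereomer.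

Step 7
Reactants: 10 (1S,4R)-4-(TBSO)-2-methyl-4-(propan-2-yl)-3-[(trimethylsilyl)ethynyl]cyclopent-2-en-1-ol
Product: 11 (1R,2S,4R,5S)-4-(TBSO)-1-methyl-4-(propan-2-yl)-5-[(trimethylsilyl)ethynyl]bicyclo[3.1.0]hexan-2-ol
Conditions: Et2Zn (4 equiv), CH2I2 (8 equiv), CH2Cl2, 0 °C → rt
Reagents that add atoms: diiodomethane, ICI
Why: Simmons–Smith cyclopropanation directed by the zinc alkoxide of the C2 hydroxyl: the methylene (C10) is delivered to the tetrasubstituted C1=C5 bond on the α face, cis to the C2 oxygen, which sets C1 (β-methyl) and C5 together; the silylated C4 oxygen cannot compete, the silylalkyne is inert to the carbenoid, and 2-methyl-3-substituted cyclopent-2-enols are known substrates.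

Step 8
Reactants: 11 (1R,2S,4R,5S)-4-(TBSO)-1-methyl-4-(propan-2-yl)-5-[(trimethylsilyl)ethynyl]bicyclo[3.1.0]hexan-2-ol
Product: 12 (1R,2S,4R,5R)-4-(TBSO)-5-ethynyl-1-methyl-4-(propan-2-yl)bicyclo[3.1.0]hexan-2-ol
Conditions: K2CO3 (cat.), MeOH, rt
Reagents that add atoms: none
Why: Base-catalysed methanolysis cleaves only the alkynyl C–Si bond; the tertiary TBS ether and the free alcohol are unaffected.

Step 9
Reactants: 12 (1R,2S,4R,5R)-4-(TBSO)-5-ethynyl-1-methyl-4-(propan-2-yl)bicyclo[3.1.0]hexan-2-ol
Product: 13 1-[(1R,2R,4S,5R)-2-(TBSO)-4-hydroxy-5-methyl-2-(propan-2-yl)bicyclo[3.1.0]hexan-1-yl]ethan-1-one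
Conditions: Ph3PAuNTf2 (3 mol %), MeOH/H2O (10:1), rt → 40 °C
Reagents that add atoms: water, O
Why: Gold-catalysed Markovnikov hydration of a terminal alkyne without added acid gives the methyl ketone (C6=O, C7H3); neutral conditions are chosen because the C4 silyloxy group sits on a cyclopropylcarbinyl carbon that would ionise in protic acid, and the C2 hydroxyl lies on the face opposite to the alkyne and cannot cyclise onto it.

Step 10
Reactants: 13 1-[(1R,2R,4S,5R)-2-(TBSO)-4-hydroxy-5-methyl-2-(propan-2-yl)bicyclo[3.1.0]hexan-1-yl]ethan-1-one
Product: 14 (1S,2R,4S,5R)-2,4-bis(TBSO)-1-[1-(TBSO)ethenyl]-5-methyl-2-(propan-2-yl)bicyclo[3.1.0]hexane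
Conditions: TBSOTf (3 equiv), Et3N (5 equiv), CH2Cl2, −78 → 0 °C
Reagents that add atoms: tert-butyldimethylsilyl trifluoromethanesulfonate, CC(C)(C)[Si](C)(C)OS(=O)(=O)C(F)(F)F
Why: Soft enolisation (silyl triflate and amine) of a methyl ketone whose other α-carbon is quaternary can give only the terminal silyl enol ether C6(OTBS)=C7, and the same reagent silylates the C2 hydroxyl.

Step 11
Reactants: 14 (1S,2R,4S,5R)-2,4-bis(TBSO)-1-[1-(TBSO)ethenyl]-5-methyl-2-(propan-2-yl)bicyclo[3.1.0]hexane; 15 1-(trimethylsilyl)propyne
Product: 16 (1R,2S,4R)-2,4,6-tris(TBSO)-9-(trimethylsilyl)dauca-5,8-diene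
Conditions: [Rh(CO)2Cl]2 (5 mol %), 15 (3 equiv), ClCH2CH2Cl, 80 °C
Reagents that add atoms: none
Why: [Rh(CO)2Cl]2 supplies a monovalent rhodium carbonyl chloride fragment that binds the C6=C7 enol ether of 14 and inserts into the adjacent cyclopropane bond C5–C10, giving a rhodacycle in which C7–C6–C5 is an η3-allyl unit and C10 a σ-alkyl ligand. Alkyne 15 then inserts into the Rh–C7 bond (C7–C8 formed), and C(sp2)–C(sp3) reductive elimination from the eight-membered rhodacycle forms C9–C10 and releases 16 with the C5=C6 silyl enol ether and the C8=C9 vinylsilane. The closest known reaction type is the rhodium-catalysed intermolecular [5+2] cycloaddition of alkynes with vinylcyclopropanes bearing an oxygen substituent or an α-substituent on the alkene; a ring-fused cyclopropane carrying a silyl enol ether as the vinyl group is a new member of that class. Ring A (seven-membered) is closed in the reductive elimination, as a metal-templated two-bond annulation and not a polar ring closure. No stereocentre is created: C5 becomes sp2, and C1, C2 and C4 are untouched. Cleavage of C5–C10 and not C5–C1 is secured because C10 is the only unsubstituted cyclopropane carbon, whereas insertion next to quaternary C1 is sterically disfavoured and would lead to a bridged ring system. The alkyne orientation rests on the bulkier Me3Si end staying away from the C–C bond formed first, so that it lies next to rhodium and ends on C9 with the methyl on C8; this is an expectation that must be verified. Reactivity is helped by the fully substituted C5, which holds the siloxyvinyl group s-cis to the C5–C10 bond, and by quaternary C1, which leaves the rhodium-bound C10 without a β-hydrogen to eliminate.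

Step 12
Reactants: 16 (1R,2S,4R)-2,4,6-tris(TBSO)-9-(trimethylsilyl)dauca-5,8-diene
Product: 18 (1R,2S,4R,5R)-2,4-bis(TBSO)dauc-8-en-6-one, via keto vinylsilane 17 (not isolated)
Conditions: CF3CO2H (5 equiv), CH2Cl2 (water-saturated), −20 → 0 °C; aq NaHCO3
Reagents that add atoms: none
Why: The acid protonates the silyl enol ether at C5 from the less hindered α face (the β face carries the C1 methyl and the C4 silyloxy group), giving the trans-fused ketone 17, and then protonates the vinylsilane at C9 (ipso), the β-silyl cation losing silicon so that the olefin stays at C8–C9 (protodesilylation); C5 is set under kinetic control because base or prolonged acid would move the β,γ-olefin into conjugation, and the two TBS ethers should survive short exposure at 0 °C.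

Step 13
Reactants: 18 (1R,2S,4R,5R)-2,4-bis(TBSO)dauc-8-en-6-one
Product: 19 (1R,2S,4R,5R)-2,4-dihydroxydauc-8-en-6-one
Conditions: HF·pyridine, pyridine, THF, 0 °C → rt
Reagents that add atoms: none
Why: Fluoride-mediated desilylation under buffered, weakly acidic conditions removes both TBS ethers without enolising the ketone (no olefin migration, no C5 epimerisation) and without the retro-aldol opening that a basic fluoride source could cause in the β-hydroxy ketone.

Step 14
Reactants: 19 (1R,2S,4R,5R)-2,4-dihydroxydauc-8-en-6-one
Product: 20 (1R,2S,4R,5S,6S)-dauc-8-ene-2,4,6-triol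
Conditions: Me4NBH(OAc)3 (5 equiv), MeCN/AcOH (1:1), −20 °C
Reagents that add atoms: none
Why: Evans–Saksena reduction: the C4 hydroxyl exchanges an acetate on boron and delivers hydride intramolecularly to the β face of the C6 ketone through a six-membered transition state, which sets C6 with the α-hydroxyl (1,3-anti to the C4 hydroxyl); the C2 hydroxyl lies on the opposite face and cannot deliver.

Step 15
Reactants: 20 (1R,2S,4R,5S,6S)-dauc-8-ene-2,4,6-triol; 21 angelic acid
Product: 23 (1R,2S,4R,5S,6S)-4-hydroxydauc-8-ene-2,6-diyl bis[(Z)-2-methylbut-2-enoate], via angelic 2,4,6-trichlorobenzoic anhydride 22 (not isolated)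
Conditions: 21 (4 equiv), 2,4,6-trichlorobenzoyl chloride (4 equiv), Et3N, toluene, rt; then 20, 80 °C
Reagents that add atoms: none
Why: Yamaguchi esterification without a nucleophilic catalyst: the mixed anhydride acylates both secondary hydroxyls on heating while the tertiary C4 hydroxyl stays free, and leaving out DMAP avoids the conjugate addition–elimination that converts angelates into tiglates.

## Compound list

1 | 2-methylcyclopentane-1,3-dione | CC1C(=O)CCC1=O | starting material
2 | 3-isobutoxy-2-methylcyclopent-2-en-1-one | CC1=C(OCC(C)C)CCC1=O | intermediate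
3 | lithium enolate of 2 (enolate double bond C5=C4, daucane numbering) | CC1=C(OCC(C)C)CC=C1[O-].[Li+] | intermediate
4 | rac-3-isobutoxy-2-methyl-5-(propan-2-yl)cyclopent-2-en-1-one | CC1=C(OCC(C)C)CC(C(C)C)C1=O | intermediate
5 | lithium enolate of 4 (tetrasubstituted, C5=C4) | CC1=C(OCC(C)C)CC(C(C)C)=C1[O-].[Li+] | intermediate
6 | (5R)-5-hydroxy-3-isobutoxy-2-methyl-5-(propan-2-yl)cyclopent-2-en-1-one | CC1=C(OCC(C)C)C[C@@](O)(C(C)C)C1=O | intermediate
7 | (5R)-5-[(tert-butyldimethylsilyl)oxy]-3-isobutoxy-2-methyl-5-(propan-2-yl)cyclopent-2-en-1-one | CC1=C(OCC(C)C)C[C@@](O[Si](C)(C)C(C)(C)C)(C(C)C)C1=O | intermediate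
8 | lithium (5R)-5-[(tert-butyldimethylsilyl)oxy]-3-isobutoxy-2-methyl-5-(propan-2-yl)-1-[(trimethylsilyl)ethynyl]cyclopent-2-en-1-olate (both C1 epimers) | CC1=C(OCC(C)C)C[C@@](O[Si](C)(C)C(C)(C)C)(C(C)C)C1([O-])C#C[Si](C)(C)C.[Li+] | intermediate
9 | (4R)-4-[(tert-butyldimethylsilyl)oxy]-2-methyl-4-(propan-2-yl)-3-[(trimethylsilyl)ethynyl]cyclopent-2-en-1-one | O=C1C[C@@](O[Si](C)(C)C(C)(C)C)(C(C)C)C(C#C[Si](C)(C)C)=C1C | intermediate
10 | (1S,4R)-4-[(tert-butyldimethylsilyl)oxy]-2-methyl-4-(propan-2-yl)-3-[(trimethylsilyl)ethynyl]cyclopent-2-en-1-ol | O[C@H]1C[C@@](O[Si](C)(C)C(C)(C)C)(C(C)C)C(C#C[Si](C)(C)C)=C1C | intermediate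
11 | (1R,2S,4R,5S)-4-[(tert-butyldimethylsilyl)oxy]-1-methyl-4-(propan-2-yl)-5-[(trimethylsilyl)ethynyl]bicyclo[3.1.0]hexan-2-ol (cyclopropane CH2 cis to the 2-hydroxyl) | C[Si](C)(C)C#C[C@]12C[C@@]1(C)[C@@H](O)C[C@@]2(O[Si](C)(C)C(C)(C)C)C(C)C | intermediate
12 | (1R,2S,4R,5R)-4-[(tert-butyldimethylsilyl)oxy]-5-ethynyl-1-methyl-4-(propan-2-yl)bicyclo[3.1.0]hexan-2-ol | C#C[C@]12C[C@@]1(C)[C@@H](O)C[C@@]2(O[Si](C)(C)C(C)(C)C)C(C)C | intermediate
13 | 1-[(1R,2R,4S,5R)-2-[(tert-butyldimethylsilyl)oxy]-4-hydroxy-5-methyl-2-(propan-2-yl)bicyclo[3.1.0]hexan-1-yl]ethan-1-one | CC(=O)[C@]12C[C@@]1(C)[C@@H](O)C[C@@]2(O[Si](C)(C)C(C)(C)C)C(C)C | intermediate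
14 | (1S,2R,4S,5R)-2,4-bis[(tert-butyldimethylsilyl)oxy]-1-{1-[(tert-butyldimethylsilyl)oxy]ethenyl}-5-methyl-2-(propan-2-yl)bicyclo[3.1.0]hexane | C=C(O[Si](C)(C)C(C)(C)C)[C@]12C[C@@]1(C)[C@@H](O[Si](C)(C)C(C)(C)C)C[C@@]2(O[Si](C)(C)C(C)(C)C)C(C)C | intermediate
15 | 1-(trimethylsilyl)propyne | CC#C[Si](C)(C)C | starting material
16 | (1R,2S,4R)-2,4,6-tris[(tert-butyldimethylsilyl)oxy]-9-(trimethylsilyl)dauca-5,8-diene (2α,4β) | C[Si](C)(C)C1=C(C)CC(O[Si](C)(C)C(C)(C)C)=C2[C@@](C)(C1)[C@@H](O[Si](C)(C)C(C)(C)C)C[C@@]2(O[Si](C)(C)C(C)(C)C)C(C)C | intermediate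
17 | (1R,2S,4R,5R)-2,4-bis[(tert-butyldimethylsilyl)oxy]-9-(trimethylsilyl)dauc-8-en-6-one (5α-H) | O=C1CC(C)=C([Si](C)(C)C)C[C@@]2(C)[C@@H](O[Si](C)(C)C(C)(C)C)C[C@@](O[Si](C)(C)C(C)(C)C)(C(C)C)[C@H]12 | intermediate
18 | (1R,2S,4R,5R)-2,4-bis[(tert-butyldimethylsilyl)oxy]dauc-8-en-6-one (5α-H) | O=C1CC(C)=CC[C@@]2(C)[C@@H](O[Si](C)(C)C(C)(C)C)C[C@@](O[Si](C)(C)C(C)(C)C)(C(C)C)[C@H]12 | intermediate
19 | (1R,2S,4R,5R)-2,4-dihydroxydauc-8-en-6-one (2α,4β-diol) | O=C1CC(C)=CC[C@@]2(C)[C@@H](O)C[C@@](O)(C(C)C)[C@H]12 | intermediate
20 | (1R,2S,4R,5S,6S)-dauc-8-ene-2,4,6-triol (2α,4β,6α) | O[C@H]1CC(C)=CC[C@@]2(C)[C@@H](O)C[C@@](O)(C(C)C)[C@H]12 | intermediate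
21 | angelic acid, (Z)-2-methylbut-2-enoic acid | C/C=C(/C)C(=O)O | starting material
22 | (Z)-2-methylbut-2-enoic 2,4,6-trichlorobenzoic anhydride | C/C=C(/C)C(=O)OC(=O)c1c(Cl)cc(Cl)cc1Cl | intermediate
23 | (1R,2S,4R,5S,6S)-4-hydroxydauc-8-ene-2,6-diyl bis[(Z)-2-methylbut-2-enoate] (2α,6α-diangeloyloxy-4β-hydroxy) | C/C=C(/C)C(=O)O[C@H]1CC(C)=CC[C@@]2(C)[C@@H](OC(=O)/C(C)=C\C)C[C@@](O)(C(C)C)[C@H]12 | target

## Step count and least certain steps

Total: 15 steps. Longest linear sequence: 15 steps (1 → 23); 15 and 21 enter at steps 11 and 15.

**Step 11 (key step).** The most likely failure is insertion of the alkyne with the opposite orientation, silicon ending on C8. The steric rule comes from less crowded vinylcyclopropanes, and here the rhodium-bound C10 is neopentyl, so the Me3Si group may avoid it. Fallback, from 14: run the cycloaddition with ethynyltrimethylsilane, which under that preference places silicon on C8 and hydrogen on C9, to give the 8-demethyl-8-(trimethylsilyl) analogue of 16 without silicon at C9, F1. Buffered fluoride (Bu4NF/AcOH, THF, −20 °C) cleaves only the enol ether to the 8-(trimethylsilyl) ketone F2. N-Iodosuccinimide in (CF3)2CHOH exchanges silicon for iodine at the same carbon to give the 8-iodo ketone F3. Negishi coupling with MeZnCl and Pd(PPh3)4 (zerovalent palladium) installs the C8 methyl and returns to the route at 18.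

**Step 12.** The most likely failure is acid-catalysed migration of the C8=C9 bond into conjugation with the C6 ketone during the time the protodesilylation needs; ionisation of the allylic C4 silyloxy group before C5 is protonated is a second possibility. Fallback, from 16: cleave only the enol ether with Bu4NF/AcOH at −20 °C and isolate 17, exchange silicon for iodine with N-iodosuccinimide in (CF3)2CHOH to give the 9-iodo ketone F4, and remove iodine by palladium-catalysed formate reduction (Pd(OAc)2, PPh3, HCO2H, Et3N, DMF), returning at 18. No strong acid is then used.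

**Step 3.** The most likely failure is poor facial discrimination by the oxaziridine, because the enolate lacks the aryl group that usually gives high induction with this reagent class. Fallback, from 4: hydroxylate enolate 5 with achiral trans-2-(phenylsulfonyl)-3-phenyloxaziridine to the racemic ketol F5, silylate as in step 4 to the racemic silyl ether F6, and treat as in step 5 to pass through the racemic alkoxide F7 to the racemic enynone F8. Step 6 is then run as a kinetic resolution with about 0.55 equivalents of catecholborane. The matched (4R) enantiomer is reduced and the route is rejoined at 10, while the (4S)-enynone F9 stays behind as ketone and is separated.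

**Step 2.** The most likely failure is elimination of the secondary iodide by the enolate together with proton transfer between enolate and product, which leaves starting material and polyalkylated material. Fallback, from 2: add enolate 3 to acetone to give the aldol adduct F10, dehydrate (MsCl, Et3N; then DBU) to the isopropylidene ketone F11, and hydrogenate the exocyclic enone double bond (H2, Pd/C, EtOAc), which returns to the route at 4.

**Step 15.** The most likely failure is incomplete acylation of the two hindered secondary hydroxyls (C2 next to quaternary C1, C6 next to C5), with Z-to-E isomerisation of the angelate if the conditions are forced. Fallback, from 20: esterify both hydroxyls with 2-[bis(2,2,2-trifluoroethoxy)phosphoryl]propanoic acid (carbodiimide, DMAP; no olefin is present to isomerise) to give the bis(phosphonopropionate) F12. A double Still–Gennari olefination with acetaldehyde (KN(SiMe3)2, 18-crown-6, THF, −78 °C) then builds both Z-2-methylbut-2-enoates directly on the substrate and arrives at 23.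

## Further compounds

F1 | step 11 | (1R,2S,4R)-2,4,6-tris[(tert-butyldimethylsilyl)oxy]-8-demethyl-8-(trimethylsilyl)dauca-5,8-diene | C1=C([Si](C)(C)C)CC(O[Si](C)(C)C(C)(C)C)=C2[C@@](C)(C1)[C@@H](O[Si](C)(C)C(C)(C)C)C[C@@]2(O[Si](C)(C)C(C)(C)C)C(C)C
F2 | step 11 | (1R,2S,4R,5R)-2,4-bis[(tert-butyldimethylsilyl)oxy]-8-demethyl-8-(trimethylsilyl)dauc-8-en-6-one | O=C1CC([Si](C)(C)C)=CC[C@@]2(C)[C@@H](O[Si](C)(C)C(C)(C)C)C[C@@](O[Si](C)(C)C(C)(C)C)(C(C)C)[C@H]12
F3 | step 11 | (1R,2S,4R,5R)-2,4-bis[(tert-butyldimethylsilyl)oxy]-8-demethyl-8-iododauc-8-en-6-one | O=C1CC(I)=CC[C@@]2(C)[C@@H](O[Si](C)(C)C(C)(C)C)C[C@@](O[Si](C)(C)C(C)(C)C)(C(C)C)[C@H]12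
F4 | step 12 | (1R,2S,4R,5R)-2,4-bis[(tert-butyldimethylsilyl)oxy]-9-iododauc-8-en-6-one | O=C1CC(C)=C(I)C[C@@]2(C)[C@@H](O[Si](C)(C)C(C)(C)C)C[C@@](O[Si](C)(C)C(C)(C)C)(C(C)C)[C@H]12
F5 | step 3 | rac-5-hydroxy-3-isobutoxy-2-methyl-5-(propan-2-yl)cyclopent-2-en-1-one | CC1=C(OCC(C)C)CC(O)(C(C)C)C1=O
F6 | step 3 | rac-5-[(tert-butyldimethylsilyl)oxy]-3-isobutoxy-2-methyl-5-(propan-2-yl)cyclopent-2-en-1-one | CC1=C(OCC(C)C)CC(O[Si](C)(C)C(C)(C)C)(C(C)C)C1=O
F7 | step 3 | racemic lithium 5-[(tert-butyldimethylsilyl)oxy]-3-isobutoxy-2-methyl-5-(propan-2-yl)-1-[(trimethylsilyl)ethynyl]cyclopent-2-en-1-olate | CC1=C(OCC(C)C)CC(O[Si](C)(C)C(C)(C)C)(C(C)C)C1([O-])C#C[Si](C)(C)C.[Li+]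
F8 | step 3 | rac-4-[(tert-butyldimethylsilyl)oxy]-2-methyl-4-(propan-2-yl)-3-[(trimethylsilyl)ethynyl]cyclopent-2-en-1-one | O=C1CC(O[Si](C)(C)C(C)(C)C)(C(C)C)C(C#C[Si](C)(C)C)=C1C
F9 | step 3 | (4S)-4-[(tert-butyldimethylsilyl)oxy]-2-methyl-4-(propan-2-yl)-3-[(trimethylsilyl)ethynyl]cyclopent-2-en-1-one | O=C1C[C@](O[Si](C)(C)C(C)(C)C)(C(C)C)C(C#C[Si](C)(C)C)=C1C
F10 | step 2 | rac-5-(2-hydroxypropan-2-yl)-3-isobutoxy-2-methylcyclopent-2-en-1-one | CC1=C(OCC(C)C)CC(C(C)(C)O)C1=O
F11 | step 2 | 3-isobutoxy-2-methyl-5-(propan-2-ylidene)cyclopent-2-en-1-one | CC1=C(OCC(C)C)CC(=C(C)C)C1=O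
F12 | step 15 | (1R,2S,4R,5S,6S)-4-hydroxydauc-8-ene-2,6-diyl bis{2-[bis(2,2,2-trifluoroethoxy)phosphoryl]propanoate} | CC(C(=O)O[C@H]1CC(C)=CC[C@@]2(C)[C@@H](OC(=O)C(C)P(=O)(OCC(F)(F)F)OCC(F)(F)F)C[C@@](O)(C(C)C)[C@H]12)P(=O)(OCC(F)(F)F)OCC(F)(F)F
A1 | alternative 1 | (1R,2S,4R,5S,6S)-6-[(tert-butyldimethylsilyl)oxy]dauc-8-ene-2,4-diol | CC(C)(C)[Si](C)(C)O[C@H]1CC(C)=CC[C@@]2(C)[C@@H](O)C[C@@](O)(C(C)C)[C@H]12
A2 | alternative 1 | ten-membered cis-1,2-epoxy-(4E,8Z)-diene with isopropyl on C4, silyl ether on C6, methyl on C1 and C8 (daucane numbering) | CC(C)(C)[Si](C)(C)O[C@H]1C/C(C)=C\C[C@@]2(C)O[C@H]2C/C(C(C)C)=C\1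
A3 | alternative 2 | cis-fused 2α,4β-dihydroxydaucane-6,9-dione (5-epi) | O=C1C[C@H](C)C(=O)C[C@@]2(C)[C@@H](O)C[C@@](O)(C(C)C)[C@@H]12
A4 | alternative 2 | 3-{[(1S,4R)-4-hydroxy-2-methyl-4-(propan-2-yl)cyclopent-2-en-1-yl]oxy}-5-methylcyclopent-2-en-1-one | CC1=C[C@](O)(C(C)C)C[C@@H]1OC2=CC(=O)C(C)C2
A5 | alternative 3 | cycloheptene carboxylic acid with the C2 carboxyl on quaternary C1, C6 silyl ether and C4 dioxolane | CC(C)(C)[Si](C)(C)O[C@H]1CC(C)=CC[C@@](C)(C(=O)O)[C@@H]1C2(C(C)C)OCCO2
A6 | alternative 3 | seven-membered lactone (C2 carbonyl, ring oxygen and vinyl group on C8, C4 dioxolane on C5, C6 silyl ether; C1 unspecified) | C=C[C@@]1(C)C[C@H](O[Si](C)(C)C(C)(C)C)[C@@H](C2(C(C)C)OCCO2)C(C)C(=O)O1
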